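The delta run still held 1.40% of its free monomer at its last reading, and I wanted to reckon that leftover for the next flask before I chose its bath.

| flask | free monomer | initiator | radical scavenger | temperature | remark | time |
|---|---|---|---|---|---|---|
| zeta | 17 mM | 48 µM | 8.5 µM | −25 °C | run made earlier |  |
| delta | 17 mM | 75 µM | 8.5 µM | 0 °C | run made earlier |  |
| eta | 17 mM | 34 µM | 13 µM | −25 °C | run made earlier |  |
| Thursday's | 17 mM | 34 µM | 8.5 µM | −20 °C |  | 15 h |
| Sunday's | 17 mM | 34 µM | 8.5 µM | 20 °C |  | 15 h |
| Friday's | 17 mM | 34 µM | 8.5 µM | 0 °C |  | 15 h |

| run | time / h | monomer in chains / % |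
|---|---|---|
| zeta | 0.833 | 0 |
| zeta | 2.50 | 0 |
| zeta | 4.00 | 0.3 |
| zeta | 6.00 | 0 |
| zeta | 10.0 | 2.2 |
| zeta | 12.0 | 20.3 |
| delta | 0.667 | 62.4 |
| delta | 1.33 | 86.3 |
| delta | 2.00 | 94.6 |
| delta | 3.00 | 96.9 |
| delta | 4.00 | 98.6 |
| eta | 2.50 | 0 |
| eta | 5.00 | 0.2 |
| eta | 8.00 | 0.4 |
| eta | 10.0 | 0.1 |
| eta | 12.0 | 0 |

(readings scatter by 0.5 percentage points)



- the flask with the highest amount of monomer in chains, in percent of the free monomer charged ("all alike" if they lie within 1.5 percentage points) (Thursday's / Sunday's / Friday's / all alike)
- final monomer in chains, as a percentage of the free monomer charged, in Thursday's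
- final monomer in chains, as a percentage of the free monomer charged, in Sunday's
- final monomer in chains, as a percentage of the free monomer charged, in Friday's

Zeta and eta looked like an induction period. Eta, with more scavenger per initiator than zeta, stayed at 0.4% or less through 12.0 h, while zeta rose between 10.0 h and 12.0 h. So I assumed that each initiator gives two radicals and each scavenger ends one. For the three new flasks that leaves 59.5 µM: the radical budget, twice the initiator charge minus the scavenger charge.

I also assumed that growing radicals end in pairs, so their level follows the square root of the radical supply. On that assumption the logarithmic rate of monomer loss decays with half the rate constant of the initiator's decay, and the falls of ln(free monomer) over equal spans form a geometric series. Its sum I called the reach, the dead-end limit of polymerisation, and on these assumptions, at one temperature, it goes as the root of the budget.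

Delta fell by 2.92 up to 2.00 h and by 1.35 in the next equal span, a ratio of 0.462, so its reach read 5.43. This is a loose reading: a scatter of 0.5 percentage points sits on a leftover of 1.40%. Delta's budget was 142 µM, so I gave Friday's, in the same bath, a reach of 3.52 and a leftover of 2.96%. Friday's 15 h is longer than delta's span of 2.00 h, so I expected that reach to be spent. In a colder bath the clock looked like the risk: zeta, at −25 °C, read 20.3% after 12.0 h. For a warmer bath I had no reach of my own, so I chose Friday's.

The forecast also chose Friday's, with 62% for Thursday's, 83% for Sunday's and 97% for Friday's. On Sunday's it said: “initiator dies faster than chains can grow (dead-end polymerisation), so conversion stalls near 83%”.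

Friday's gave 99.0%, with 1.0% free monomer left against my reckoned 2.96%, Sunday's 82.7% and Thursday's 75.1%, which is 13 points above the forecast, with 71% of Thursday's initiator left at 15.0 h.

    initiator → 2 initiating radical (k = 0.0225 h⁻¹, Ea = 91.0 kJ mol⁻¹)
    free monomer + initiating radical → growing radical + monomer in chains (k = 4.08 × 10⁵ M⁻¹ s⁻¹, Ea = 26.0 kJ mol⁻¹)
    free monomer + growing radical → monomer in chains + growing radical, rate k3*[growing radical]*[free monomer] (k = 16400 M⁻¹ s⁻¹, Ea = 21.0 kJ mol⁻¹)
    2 growing radical → dead chain (k = 2.50 × 10⁷ M⁻¹ s⁻¹, Ea = 16.0 kJ mol⁻¹)
    growing radical + radical scavenger → ended chains (k = 4.20 × 10⁷ M⁻¹ s⁻¹, Ea = 14.0 kJ mol⁻¹)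
    (constants at −20 °C)

Sunday's stopped with initiator at 0% and 17% free monomer, a reach of 1.75 on its budget of 59.5 µM. The neighbouring flask was Sunday's with 0.14 mM of initiator, which raises the budget to 272 µM. The root rule multiplies the reach by 2.14, to 3.75, and that leaves 2.36% free monomer. The neighbouring flask ended with 2.2% free monomer.

The readings come from a simulation with constants of no real substance.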